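All runs are calculated with made-up constants.

Late in the earlier runs I found the electrophile at 15.7 %, 14.8 % and 14.4 % after 15.0 h, with free base at 0.68 equiv, 1.1 equiv and 1.5 equiv. That is a spread of 1.3 percentage points against a scatter of 1 point, so I reckoned without the base.

| flask | electrophile | nucleophile | free base | protic impurity | remark | time |
|---|---|---|---|---|---|---|
| birch | 0.090 M | 1.1 equiv (fed, over 8.0 h) | 0.68 equiv | 9 mM | run made earlier |  |
| alder | 0.090 M | 1.1 equiv (fed, over 8.0 h) | 1.1 equiv | 9 mM | run made earlier |  |
| elm | 0.090 M | 1.1 equiv (fed, over 8.0 h) | 1.5 equiv | 9 mM | run made earlier |  |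
| amber | 0.090 M | 1.10 equiv (fed, over 8.0 h) | 0.800 equiv | 9.00 mM |  | 15 h |
| teal | 0.090 M | 1.10 equiv (fed, over 8.0 h) | 1.60 equiv | 9.00 mM |  | 15 h |

| run | time / h | electrophile / % | target / % |
|---|---|---|---|
| birch | 1.33 | 74.4 | 0.5 |
| birch | 2.50 | 60.4 | 1.2 |
| birch | 4.00 | 48.0 | 4.0 |
| birch | 8.00 | 27.4 | 8.7 |
| birch | 15.0 | 15.7 | 16.2 |
| alder | 1.33 | 74.3 | 0.4 |
| alder | 4.00 | 48.3 | 4.8 |
| alder | 8.00 | 30.0 | 9.5 |
| alder | 10.0 | 23.3 | 11.1 |
| alder | 15.0 | 14.8 | 16.0 |
| elm | 1.33 | 75.0 | 0.6 |
| elm | 2.50 | 60.1 | 1.2 |
| elm | 4.00 | 46.4 | 3.5 |
| elm | 8.00 | 28.8 | 8.6 |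
| elm | 15.0 | 14.4 | 16.1 |

(readings scatter by 1 percentage point)

- a species is counted by the electrophile in it: one homo dimer counts as two
- reactions considered so far: electrophile + nucleophile -> acid set free + target; nucleophile + acid set free <-> protonated nucleophile; acid set free + free base <-> salt of the base; 2 electrophile -> homo dimer; nucleophile + protic impurity -> quenched reagent

* part of the electrophile that has reacted at the end, amber
* part of the electrophile that has reacted at the end, teal
* what raising the equivalents of free base from its lowest to its highest value here does to the part of the electrophile that has reacted (changes below 5 percentage points count as none) (it rises / it falls / no change)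

I drew the alder curve as the reciprocal of the fraction of electrophile left, which climbs in a straight line under a rate law second order in the electrophile. At the start it rose by 0.260 h⁻¹, which put the crossing of half the charge near 3.85 h, and alder read 48.3 % at 4.00 h. From the end of the feed at 8.00 h to 15.0 h it rose by 0.489 h⁻¹, faster than at the start, while the target grew from 9.5 % to 16.0 %.

To join the two ends I took the rise of the reciprocal in alder from the start to 15.0 h, per hour and per molar of electrophile charged, an effective second-order constant read from the readings and averaged over that time, of 4.26 M⁻¹ h⁻¹. The homo dimer and the target both form in second-order steps, and with the equivalents of nucleophile and the feed time held I took this constant times electrophile charged times time as my estimate of the rise. For amber and teal, which have the electrophile charge and time of alder, my reckoning gave 85.2 % reacted.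

The forecast gave 85 % for amber, 85 % for teal and no change: “Both runs should reach about 85% conversion, so no change.”

The flask gave 85.8 % for amber and 85.8 % for teal; from the lowest to the highest free base the part reacted moved by 0.0068 points, which counts as no change. In amber, 99.8 % of the free base stood unbound at the end. Carried to 150 h, my constant gave 98.3 % reacted in amber, and the flask gave 99.9 %.

    electrophile + nucleophile → acid set free + target (k = 0.710 M⁻¹ h⁻¹)
    nucleophile + acid set free ⇌ protonated nucleophile, settled at all times (K = 16000 M⁻¹)
    acid set free + free base ⇌ salt of the base (K = 2.90 × 10⁵ M⁻¹, k = 22.0 M⁻¹ h⁻¹)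
    2 electrophile → homo dimer (k = 1.40 M⁻¹ h⁻¹)
    nucleophile + protic impurity → quenched reagent (k = 22.0 M⁻¹ h⁻¹)

For the neighbour charged with 0.054 M of electrophile, the same constant gave 77.5 % reacted at 15 h. The computed flask gave 75.8 %.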